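**Retrosynthetic overview**

1. Numbering used for the tricycle (longipinane type): C1 = ketone carbon; C2=C3 = enone alkene (C12 = methyl on C3); C4 and C11 = the cyclobutane CH carbons that carry C3 and C1; C5 (H) and C10 (C13 methyl) = the other two cyclobutane carbons; C6–C9 = the four-carbon bridge from C5 to C10 (C14 methyl and C15 CH2O on C6). Last disconnection: the three angelate C–O bonds, made in two operations (primary C15 ester, then both secondary esters) from the triol.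
2. Key disconnection C1–C2 of the cyclohexenone (ring A: C1–C2–C3–C4–C5–C11). C1 is inserted as a masked acyl cation (C2 of a 1,3-dithiane) between the bridging carbonyl carbon of a bicyclo[4.1.1]octan-8-one (future C11) and the CH2= terminus of an allylsilane on the opposite one-carbon bridge (future C4); ring A closes through C1–C2 in the same flask.
3. Feature that allows it: C4 and C11 are the two one-carbon bridges of a cyclobutane puckered by the C6–C9 bridge, so groups on them anti to that bridge are 1,3-cis and about 3 Å apart. C11 is flanked by a bridgehead CH (C5) and a quaternary carbon (C10), so its ketone cannot enolise and its exocyclic C=C can be protonated only at C11.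
4. The cyclobutane (C4–C5–C11–C10) and the seven-membered ring are formed together one step earlier by an intramolecular ketene–diene [2+2] cycloaddition of an acyclic acid (bonds C5–C11 and C4–C10).
5. The acid is built linearly: quaternary C6 and C7 by a reagent-controlled allylboration with an allene-derived (Z)-allylborane, C9 by an Evans aldol reaction, the silyl-bearing diene by a Heck coupling. Ring order: seven-membered ring + cyclobutane, then ring A.

Key step: step 12

Remark on the chemistry: angelic anhydride [(2Z)-2-methylbut-2-enoic anhydride] is assumed to be a purchasable reagent and is used as the acyl donor for all three esters.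

**Step 1**
Reactants: 1 4-chlorobut-2-yn-1-ol
Product: 2 2-methylbuta-2,3-dien-1-ol
Conditions: MeMgBr (2.2 equiv), CuI (10 mol %), Et2O, −20 → 20 °C
Reagents that add atoms: methylmagnesium bromide, C[Mg]Br
Why: Copper-catalysed anti-SN2′ substitution of the propargylic chloride by the Grignard reagent delivers the 1,1-disubstituted allene, and no stereocentre is formed.

**Step 2**
Reactants: 2 2-methylbuta-2,3-dien-1-ol
Product: 3 tert-butyl[(2-methylbuta-2,3-dien-1-yl)oxy]diphenylsilane (TBDPS = tert-butyldiphenylsilyl)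
Conditions: TBDPSCl, imidazole, DMF, 20 °C
Reagents that add atoms: tert-butyl(chloro)diphenylsilane, CC(C)(C)[Si](Cl)(c1ccccc1)c1ccccc1
Why: Imidazole-promoted silylation of a primary alcohol gives a bulky silyl ether that later differentiates the two substituents of the allene terminus.

**Step 3**
Reactants: 3 tert-butyl[(2-methylbuta-2,3-dien-1-yl)oxy]diphenylsilane; 4 3-[(tert-butyldimethylsilyl)oxy]propanal (TBS = tert-butyldimethylsilyl)
Product: 6 (3R,4S)-1-(TBS-oxy)-4-[(TBDPS-oxy)methyl]-4-methylhex-5-en-3-ol, via allylborane 5 (not isolated)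
Conditions: (−)-diisopinocampheylborane, THF, −25 °C; then 4, −78 → 0 °C; NaOH, H2O2
Reagents that add atoms: none
Why: Hydroboration of the allene anti to the CH2OSi group should give the (Z)-γ,γ-disubstituted allylborane kinetically, and its allylboration of 4 through a chair transition state places CH2OSi syn and CH3 anti to the new hydroxyl (4S, the later C6), while the isopinocampheyl groups derived from (+)-α-pinene direct attack to the Si face of the aldehyde (3R, the later C7).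

**Step 4**
Reactants: 6 (3R,4S)-1-(TBS-oxy)-4-[(TBDPS-oxy)methyl]-4-methylhex-5-en-3-ol
Product: 7 (3R,4S)-1,3-bis(TBS-oxy)-4-[(TBDPS-oxy)methyl]-4-methylhex-5-ene
Conditions: TBSOTf, 2,6-lutidine, CH2Cl2, −78 → 0 °C
Reagents that add atoms: tert-butyldimethylsilyl trifluoromethanesulfonate, CC(C)(C)[Si](C)(C)OS(=O)(=O)C(F)(F)F
Why: Silyl triflate silylation protects the hindered secondary alcohol without touching a stereocentre.

**Step 5**
Reactants: 7 (3R,4S)-1,3-bis(TBS-oxy)-4-[(TBDPS-oxy)methyl]-4-methylhex-5-ene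
Product: 8 (3R,4S)-3-(TBS-oxy)-4-[(TBDPS-oxy)methyl]-4-methylhex-5-en-1-ol
Conditions: camphor-10-sulfonic acid (10 mol %), MeOH–CH2Cl2, 0 °C
Reagents that add atoms: none
Why: Acid-catalysed methanolysis (chemoselective desilylation) should remove the unhindered primary TBS ether much faster than the neopentyl secondary TBS ether and the TBDPS ether.

**Step 6**
Reactants: 8 (3R,4S)-3-(TBS-oxy)-4-[(TBDPS-oxy)methyl]-4-methylhex-5-en-1-ol
Product: 9 (3R,4S)-3-(TBS-oxy)-4-[(TBDPS-oxy)methyl]-4-methylhex-5-enal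
Conditions: Dess–Martin periodinane, NaHCO3, CH2Cl2, 20 °C
Reagents that add atoms: none
Why: Buffered Dess–Martin oxidation converts the primary alcohol into the aldehyde without β-elimination of the silyloxy group.

**Step 7**
Reactants: 9 (3R,4S)-3-(TBS-oxy)-4-[(TBDPS-oxy)methyl]-4-methylhex-5-enal; 10 (4S)-4-benzyl-3-propanoyl-1,3-oxazolidin-2-one
Product: 12 (4S)-4-benzyl-3-{(2S,3R,5R,6S)-5-(TBS-oxy)-6-[(TBDPS-oxy)methyl]-3-hydroxy-2,6-dimethyloct-7-enoyl}-1,3-oxazolidin-2-one, via boron enolate 11 (not isolated)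
Conditions: 10, n-Bu2BOTf, i-Pr2NEt, CH2Cl2, −78 → 0 °C; then 9, −78 → 0 °C; H2O2, MeOH, pH 7 buffer
Reagents that add atoms: none
Why: Evans syn-aldol reaction in which the (Z)-boron enolate adds through a Zimmerman–Traxler transition state under auxiliary control, setting 3R (the later C9) and 2S (a sacrificial centre that becomes the ketene carbon).

**Step 8**
Reactants: 12 (4S)-4-benzyl-3-{(2S,3R,5R,6S)-5-(TBS-oxy)-6-[(TBDPS-oxy)methyl]-3-hydroxy-2,6-dimethyloct-7-enoyl}-1,3-oxazolidin-2-one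
Product: 13 (4S)-4-benzyl-3-{(2S,3R,5R,6S)-3,5-bis(TBS-oxy)-6-[(TBDPS-oxy)methyl]-2,6-dimethyloct-7-enoyl}-1,3-oxazolidin-2-one
Conditions: TBSOTf, 2,6-lutidine, CH2Cl2, −78 → 0 °C
Reagents that add atoms: tert-butyldimethylsilyl trifluoromethanesulfonate, CC(C)(C)[Si](C)(C)OS(=O)(=O)C(F)(F)F
Why: Silyl triflate silylation of the aldol hydroxyl blocks retro-aldol cleavage and gives a uniform set of fluoride-labile protecting groups.

**Step 9**
Reactants: 13 (4S)-4-benzyl-3-{(2S,3R,5R,6S)-3,5-bis(TBS-oxy)-6-[(TBDPS-oxy)methyl]-2,6-dimethyloct-7-enoyl}-1,3-oxazolidin-2-one; 14 (2-bromoprop-2-en-1-yl)trimethylsilane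
Product: 15 (4S)-4-benzyl-3-{(2S,3R,5R,6S,7E)-3,5-bis(TBS-oxy)-6-[(TBDPS-oxy)methyl]-2,6-dimethyl-9-[(trimethylsilyl)methyl]deca-7,9-dienoyl}-1,3-oxazolidin-2-one
Conditions: Pd(OAc)2 (10 mol %), n-Bu4NCl, NaHCO3, DMF, 60 °C
Reagents that add atoms: none
Why: Heck reaction in which carbopalladation at the unhindered CH2 terminus of the vinyl group and syn β-hydride elimination (no β-hydrogen on the quaternary side) should give the (E)-1,3-diene that carries the allylsilane.

**Step 10**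
Reactants: 15 (4S)-4-benzyl-3-{(2S,3R,5R,6S,7E)-3,5-bis(TBS-oxy)-6-[(TBDPS-oxy)methyl]-2,6-dimethyl-9-[(trimethylsilyl)methyl]deca-7,9-dienoyl}-1,3-oxazolidin-2-one
Product: 16 (2S,3R,5R,6S,7E)-3,5-bis(TBS-oxy)-6-[(TBDPS-oxy)methyl]-2,6-dimethyl-9-[(trimethylsilyl)methyl]deca-7,9-dienoic acid
Conditions: LiOH, H2O2, THF–H2O, 0 °C; then Na2SO3; NaHSO4 to pH 4
Reagents that add atoms: hydrogen peroxide (as lithium hydroperoxide), OO
Why: Lithium hydroperoxide cleaves the imide at the exocyclic carbonyl (standard auxiliary removal) and should leave silyl ethers, diene and allylsilane untouched.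

**Step 11**
Reactants: 16 (2S,3R,5R,6S,7E)-3,5-bis(TBS-oxy)-6-[(TBDPS-oxy)methyl]-2,6-dimethyl-9-[(trimethylsilyl)methyl]deca-7,9-dienoic acid
Product: 19 (1S,2R,4R,5S,6R,7S)-2,4-bis(TBS-oxy)-5-[(TBDPS-oxy)methyl]-1,5-dimethyl-7-[3-(trimethylsilyl)prop-1-en-2-yl]bicyclo[4.1.1]octan-8-one, via acid chloride 17 (not isolated), via ketene 18 (not isolated)
Conditions: 1-chloro-N,N,2-trimethylprop-1-en-1-amine, CH2Cl2, 0 °C; then slow addition to Et3N, toluene, 110 °C (0.005 M)
Reagents that add atoms: none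
Why: Intramolecular ketene–diene [2+2] cycloaddition in which the ketene carbonyl carbon bonds to the proximal diene carbon and the ketene α-carbon to the allyl-stabilised internal carbon, closing the seven-membered ring and the cyclobutanone as a bridged bicycle; the E-alkene puts the C7 side chain anti to the four-carbon bridge, and the approach that keeps the bulky C5–CH2OSi and C2–OSi groups beside the flat ketene carbon C8 (away from C7–H) is expected to set C1, C6 and C7 as drawn.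

**Step 12**
Reactants: 19 (1S,2R,4R,5S,6R,7S)-2,4-bis(TBS-oxy)-5-[(TBDPS-oxy)methyl]-1,5-dimethyl-7-[3-(trimethylsilyl)prop-1-en-2-yl]bicyclo[4.1.1]octan-8-one; 20 2-(trimethylsilyl)-1,3-dithiane
Product: 23 (4R,5S,6S,7R,9R,10R,11R)-7,9-bis(TBS-oxy)-15-(TBDPS-oxy)longipin-3(12)-en-1-one propane-1,3-diyl dithioketal, via lithiated dithiane 21 (not isolated), via ketene dithioacetal 22 (not isolated)
Conditions: 20, n-BuLi, THF, −30 °C; then 19, −78 → 20 °C; then solvent change to CH2Cl2, CF3CO2H, −40 → 0 °C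
Reagents that add atoms: none
Why: Peterson olefination of the non-enolisable bridging ketone (C8 of 19, C11 of the target) inserts the future C1 as a ketene dithioacetal carbon, CF3CO2H then protonates the electron-rich C11=C1 bond at C11 to give a 2-alkyl-1,3-dithian-2-ylium ion (a masked acyl cation), this is captured by the CH2= terminus (C2) of the allylsilane, and the β-silyl cation at C3 loses Me3Si to leave the exocyclic alkene. The closest known reaction types are the acid-initiated cation–olefin cyclisation of ketene dithioacetals and the allylsilane-terminated (Hosomi–Sakurai-type) cyclisation. Ring A (C1–C2–C3–C4–C5–C11) is closed by the C1–C2 bond in a 6-endo-trig attack of the allylsilane π bond on the exocyclic cation carbon, which completes the bicyclo[3.1.1]heptane and the tricyclic skeleton. The only new stereocentre, C11, is set by the ring closure itself: protonation is reversible and only the epimer with the dithianylium group anti to the four-carbon bridge, 1,3-cis to the C4 side chain, can reach C2, so both epimers should funnel into one product (Curtin–Hammett). The step needs C-protonation of the ketene dithioacetal to outrun protodesilylation, and it needs termination without Wagner–Meerwein shift of the adjacent cyclobutane bond; the much higher basicity of the S,S-ketene acetal should secure the first, and the β-silicon effect, which stabilises the charge at C3 until silicon leaves as Me3SiOCOCF3, the second.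

**Step 13**
Reactants: 23 (4R,5S,6S,7R,9R,10R,11R)-7,9-bis(TBS-oxy)-15-(TBDPS-oxy)longipin-3(12)-en-1-one propane-1,3-diyl dithioketal
Product: 25 (4R,5S,6S,7R,9R,10R,11R)-7,9-bis(TBS-oxy)-15-(TBDPS-oxy)longipin-2-en-1-one, via deconjugated enone 24 (not isolated)
Conditions: PhI(OCOCF3)2, MeCN–H2O, 0 °C; then 1,8-diazabicyclo[5.4.0]undec-7-ene (20 mol %), CH2Cl2, 20 °C
Reagents that add atoms: water, O
Why: Oxidative dithioketal hydrolysis with the hypervalent iodine reagent unmasks the C1 ketone, and base-mediated β,γ→α,β isomerisation through the dienolate should move the exocyclic alkene into conjugation to give the trisubstituted enone without affecting a stereocentre.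

**Step 14**
Reactants: 25 (4R,5S,6S,7R,9R,10R,11R)-7,9-bis(TBS-oxy)-15-(TBDPS-oxy)longipin-2-en-1-one
Product: 26 (4R,5S,6S,7R,9R,10R,11R)-7,9,15-trihydroxylongipin-2-en-1-one
Conditions: HF·pyridine, THF, 0 → 40 °C
Reagents that add atoms: none
Why: Fluoride-mediated global desilylation in a weakly acidic medium should free the three hydroxyls without base-induced reactions of the enone.

**Step 15**
Reactants: 26 (4R,5S,6S,7R,9R,10R,11R)-7,9,15-trihydroxylongipin-2-en-1-one; 27 angelic anhydride [(2Z)-2-methylbut-2-enoic anhydride]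
Product: 29 (4R,5S,6S,7R,9R,10R,11R)-15-(angeloyloxy)-7,9-dihydroxylongipin-2-en-1-one, via lithium alkoxide 28 (not isolated)
Conditions: LiN(SiMe3)2 (1.0 equiv), THF, −78 °C; then 27 (1.05 equiv), −78 → −20 °C; aq. NH4Cl
Reagents that add atoms: none
Why: Acylation of a lithium alkoxide by a symmetrical anhydride without a nucleophilic catalyst (base-mediated esterification), in which the unhindered primary C15 alkoxide should react much faster than the two secondary alkoxides next to quaternary carbons with which it equilibrates, and the Z geometry should be retained because no amine catalyst is present that could add to the acyl donor; no stereocentre is affected.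

**Step 16**
Reactants: 29 (4R,5S,6S,7R,9R,10R,11R)-15-(angeloyloxy)-7,9-dihydroxylongipin-2-en-1-one; 27 angelic anhydride [(2Z)-2-methylbut-2-enoic anhydride]
Product: 31 (4R,5S,6S,7R,9R,10R,11R)-7,9,15-tris(angeloyloxy)longipin-2-en-1-one (CNP0266467.1), via dilithium dialkoxide 30 (not isolated)
Conditions: LiN(SiMe3)2 (2.0 equiv), THF, −78 °C; then 27 (3 equiv), −78 → 0 °C; aq. NH4Cl
Reagents that add atoms: none
Why: The same alkoxide acylation with the anhydride in excess (one anhydride molecule is consumed per hydroxyl) should esterify both hindered secondary hydroxyls at C7 and C9 with retention of the Z geometry, the enone tolerating the conditions because C11–H is a bridgehead hydrogen that cannot be removed and the hydroxyls are deprotonated before the γ-methyl group; no stereocentre is affected.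

**Compound list**

1 | 4-chlorobut-2-yn-1-ol | OCC#CCCl | starting material
2 | 2-methylbuta-2,3-dien-1-ol | C=C=C(C)CO | intermediate
3 | tert-butyl[(2-methylbuta-2,3-dien-1-yl)oxy]diphenylsilane | C=C=C(C)CO[Si](c1ccccc1)(c1ccccc1)C(C)(C)C | intermediate
4 | 3-[(tert-butyldimethylsilyl)oxy]propanal | O=CCCO[Si](C)(C)C(C)(C)C | starting material
5 | [(2Z)-4-(TBDPS-oxy)-3-methylbut-2-en-1-yl]bis(isopinocampheyl)borane, from (−)-diisopinocampheylborane | C[C@H]1[C@H](B(C/C=C(/C)CO[Si](c5ccccc5)(c5ccccc5)C(C)(C)C)[C@H]3[C@H](C)[C@H]4C[C@@H](C3)C4(C)C)C[C@@H]2C[C@H]1C2(C)C | intermediate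
6 | (3R,4S)-1-(TBS-oxy)-4-[(TBDPS-oxy)methyl]-4-methylhex-5-en-3-ol | CC(C)(C)[Si](c1ccccc1)(c1ccccc1)OC[C@]([C@H](O)CCO[Si](C)(C)C(C)(C)C)(C)C=C | intermediate
7 | (3R,4S)-1,3-bis(TBS-oxy)-4-[(TBDPS-oxy)methyl]-4-methylhex-5-ene | CC(C)(C)[Si](c1ccccc1)(c1ccccc1)OC[C@]([C@H](O[Si](C)(C)C(C)(C)C)CCO[Si](C)(C)C(C)(C)C)(C)C=C | intermediate
8 | (3R,4S)-3-(TBS-oxy)-4-[(TBDPS-oxy)methyl]-4-methylhex-5-en-1-ol | CC(C)(C)[Si](c1ccccc1)(c1ccccc1)OC[C@]([C@H](O[Si](C)(C)C(C)(C)C)CCO)(C)C=C | intermediate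
9 | (3R,4S)-3-(TBS-oxy)-4-[(TBDPS-oxy)methyl]-4-methylhex-5-enal | CC(C)(C)[Si](c1ccccc1)(c1ccccc1)OC[C@]([C@H](O[Si](C)(C)C(C)(C)C)CC=O)(C)C=C | intermediate
10 | (4S)-4-benzyl-3-propanoyl-1,3-oxazolidin-2-one | CCC(=O)N1[C@@H](Cc2ccccc2)COC1=O | starting material
11 | dibutylboron (Z)-enolate of 10 | C/C=C(\OB(CCCC)CCCC)N1[C@@H](Cc2ccccc2)COC1=O | intermediate
12 | (4S)-4-benzyl-3-{(2S,3R,5R,6S)-5-(TBS-oxy)-6-[(TBDPS-oxy)methyl]-3-hydroxy-2,6-dimethyloct-7-enoyl}-1,3-oxazolidin-2-one | CC(C)(C)[Si](c1ccccc1)(c1ccccc1)OC[C@]([C@H](O[Si](C)(C)C(C)(C)C)C[C@@H](O)[C@H](C)C(=O)N1[C@@H](Cc2ccccc2)COC1=O)(C)C=C | intermediate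
13 | (4S)-4-benzyl-3-{(2S,3R,5R,6S)-3,5-bis(TBS-oxy)-6-[(TBDPS-oxy)methyl]-2,6-dimethyloct-7-enoyl}-1,3-oxazolidin-2-one | CC(C)(C)[Si](c1ccccc1)(c1ccccc1)OC[C@]([C@H](O[Si](C)(C)C(C)(C)C)C[C@@H](O[Si](C)(C)C(C)(C)C)[C@H](C)C(=O)N1[C@@H](Cc2ccccc2)COC1=O)(C)C=C | intermediate
14 | (2-bromoprop-2-en-1-yl)trimethylsilane | C=C(Br)C[Si](C)(C)C | starting material
15 | (4S)-4-benzyl-3-{(2S,3R,5R,6S,7E)-3,5-bis(TBS-oxy)-6-[(TBDPS-oxy)methyl]-2,6-dimethyl-9-[(trimethylsilyl)methyl]deca-7,9-dienoyl}-1,3-oxazolidin-2-one | CC(C)(C)[Si](c1ccccc1)(c1ccccc1)OC[C@]([C@H](O[Si](C)(C)C(C)(C)C)C[C@@H](O[Si](C)(C)C(C)(C)C)[C@H](C)C(=O)N1[C@@H](Cc2ccccc2)COC1=O)(C)/C=C/C(=C)C[Si](C)(C)C | intermediate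
16 | (2S,3R,5R,6S,7E)-3,5-bis(TBS-oxy)-6-[(TBDPS-oxy)methyl]-2,6-dimethyl-9-[(trimethylsilyl)methyl]deca-7,9-dienoic acid | CC(C)(C)[Si](c1ccccc1)(c1ccccc1)OC[C@]([C@H](O[Si](C)(C)C(C)(C)C)C[C@@H](O[Si](C)(C)C(C)(C)C)[C@H](C)C(=O)O)(C)/C=C/C(=C)C[Si](C)(C)C | intermediate
17 | acid chloride of 16 | CC(C)(C)[Si](c1ccccc1)(c1ccccc1)OC[C@]([C@H](O[Si](C)(C)C(C)(C)C)C[C@@H](O[Si](C)(C)C(C)(C)C)[C@H](C)C(=O)Cl)(C)/C=C/C(=C)C[Si](C)(C)C | intermediate
18 | (3R,5R,6S,7E)-3,5-bis(TBS-oxy)-6-[(TBDPS-oxy)methyl]-2,6-dimethyl-9-[(trimethylsilyl)methyl]deca-1,7,9-trien-1-one (ketene) | CC(C)(C)[Si](c1ccccc1)(c1ccccc1)OC[C@]([C@H](O[Si](C)(C)C(C)(C)C)C[C@@H](O[Si](C)(C)C(C)(C)C)C(C)=C=O)(C)/C=C/C(=C)C[Si](C)(C)C | intermediate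
19 | (1S,2R,4R,5S,6R,7S)-2,4-bis(TBS-oxy)-5-[(TBDPS-oxy)methyl]-1,5-dimethyl-7-[3-(trimethylsilyl)prop-1-en-2-yl]bicyclo[4.1.1]octan-8-one (C7 side chain anti to the C2–C5 bridge) | CC(C)(C)[Si](c1ccccc1)(c1ccccc1)OC[C@]1(C)[C@@H]2C(=O)[C@]([C@H]2C(=C)C[Si](C)(C)C)(C)[C@H](O[Si](C)(C)C(C)(C)C)C[C@H]1O[Si](C)(C)C(C)(C)C | intermediate
20 | 2-(trimethylsilyl)-1,3-dithiane | C[Si](C)(C)C1SCCCS1 | starting material
21 | 2-lithio-2-(trimethylsilyl)-1,3-dithiane | [Li]C1([Si](C)(C)C)SCCCS1 | intermediate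
22 | 2-{(1R,2R,4R,5S,6R,7S)-2,4-bis(TBS-oxy)-5-[(TBDPS-oxy)methyl]-1,5-dimethyl-7-[3-(trimethylsilyl)prop-1-en-2-yl]bicyclo[4.1.1]octan-8-ylidene}-1,3-dithiane | CC(C)(C)[Si](c1ccccc1)(c1ccccc1)OC[C@]1(C)[C@@H]2C(=C3SCCCS3)[C@]([C@H]2C(=C)C[Si](C)(C)C)(C)[C@H](O[Si](C)(C)C(C)(C)C)C[C@H]1O[Si](C)(C)C(C)(C)C | intermediate
23 | (4R,5S,6S,7R,9R,10R,11R)-7,9-bis(TBS-oxy)-15-(TBDPS-oxy)longipin-3(12)-en-1-one propane-1,3-diyl dithioketal | CC(C)(C)[Si](c1ccccc1)(c1ccccc1)OC[C@]1(C)[C@@H]2[C@H]3C4(SCCCS4)CC(=C)[C@@H]2[C@@]3(C)[C@H](O[Si](C)(C)C(C)(C)C)C[C@H]1O[Si](C)(C)C(C)(C)C | intermediate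
24 | (4R,5S,6S,7R,9R,10R,11R)-7,9-bis(TBS-oxy)-15-(TBDPS-oxy)longipin-3(12)-en-1-one | CC(C)(C)[Si](c1ccccc1)(c1ccccc1)OC[C@]1(C)[C@@H]2[C@H]3C(=O)CC(=C)[C@@H]2[C@@]3(C)[C@H](O[Si](C)(C)C(C)(C)C)C[C@H]1O[Si](C)(C)C(C)(C)C | intermediate
25 | (4R,5S,6S,7R,9R,10R,11R)-7,9-bis(TBS-oxy)-15-(TBDPS-oxy)longipin-2-en-1-one | CC(C)(C)[Si](c1ccccc1)(c1ccccc1)OC[C@]1(C)[C@@H]2[C@H]3C(=O)C=C(C)[C@@H]2[C@@]3(C)[C@H](O[Si](C)(C)C(C)(C)C)C[C@H]1O[Si](C)(C)C(C)(C)C | intermediate
26 | (4R,5S,6S,7R,9R,10R,11R)-7,9,15-trihydroxylongipin-2-en-1-one | OC[C@]1(C)[C@@H]2[C@H]3C(=O)C=C(C)[C@@H]2[C@@]3(C)[C@H](O)C[C@H]1O | intermediate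
27 | angelic anhydride [(2Z)-2-methylbut-2-enoic anhydride] | C/C=C(/C)C(=O)OC(=O)/C(C)=C\C | starting material
28 | lithium C15-alkoxide of 26 | [Li]OC[C@]1(C)[C@@H]2[C@H]3C(=O)C=C(C)[C@@H]2[C@@]3(C)[C@H](O)C[C@H]1O | intermediate
29 | (4R,5S,6S,7R,9R,10R,11R)-15-(angeloyloxy)-7,9-dihydroxylongipin-2-en-1-one | C/C=C(/C)C(=O)OC[C@]1(C)[C@@H]2[C@H]3C(=O)C=C(C)[C@@H]2[C@@]3(C)[C@H](O)C[C@H]1O | intermediate
30 | dilithium C7,C9-dialkoxide of 29 | C/C=C(/C)C(=O)OC[C@]1(C)[C@@H]2[C@H]3C(=O)C=C(C)[C@@H]2[C@@]3(C)[C@H](O[Li])C[C@H]1O[Li] | intermediate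
31 | (4R,5S,6S,7R,9R,10R,11R)-7,9,15-tris(angeloyloxy)longipin-2-en-1-one (CNP0266467.1) | C/C=C(/C)C(=O)OC[C@]1(C)[C@@H]2[C@H]3C(=O)C=C(C)[C@@H]2[C@@]3(C)[C@H](OC(=O)/C(C)=C\C)C[C@H]1OC(=O)/C(C)=C\C | target

**Step count and risks**

Total step count: 16. Longest linear sequence: 16 steps (1 → 31; 14 steps from 4).

Three steps most likely to fail:

1. Step 11 (ketene [2+2]). The hindered methyl(alkyl)ketene closes a seven-membered ring slowly, so ketene dimerisation or ene-type acylation may compete, and the facial preference of the diene may be incomplete. Fallback by known keteniminium chemistry, setting out from 16 and coming back at 19: acid 16 is converted through 17 with pyrrolidine into the pyrrolidine amide F1. Triflic anhydride and 2,4,6-collidine in 1,2-dichloroethane generate the keteniminium triflate F2, a much stronger electrophile, which should undergo the same intramolecular [2+2] at or below 40 °C to the cyclobutaniminium triflate F3. Aqueous NaHCO3 hydrolyses F3 to ketone 19.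

2. Step 12 (key step). Addition of the bulky lithiated dithiane to the shielded bridging carbonyl may be slow, or the allylsilane may undergo protodesilylation before C–C bond formation. Fallback by known chemistry with the same C1–C2 ring closure, setting out from 19 and coming back at 25: van Leusen reductive cyanation (TosMIC, t-BuOK, DME–EtOH) gives the nitrile F4, whose C8 epimers equilibrate under the basic conditions. i-Bu2AlH reduces it to the aldehyde F5. BF3·OEt2 triggers an intramolecular Hosomi–Sakurai allylation that closes ring A to the homoallylic alcohol F6. Dess–Martin oxidation gives 24 and 1,8-diazabicyclo[5.4.0]undec-7-ene gives 25.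

3. Step 16 (esterification of the two secondary hydroxyls). Acylation of the two hydroxyls flanked by quaternary carbons may stay incomplete, and γ-deprotonation of the enone or Z→E isomerisation of the acyl groups may compete on prolonged exposure to base. Fallback by known chemistry, setting out from 29 and coming back at 31: diol 29 is esterified (DCC, catalytic DMAP, CH2Cl2) with 2-[bis(2,2,2-trifluoroethoxy)phosphoryl]propanoic acid to the bis(phosphonopropanoate) F7. A twofold Still–Gennari olefination with acetaldehyde (KN(SiMe3)2, 18-crown-6, THF, −78 °C) then builds the two remaining (Z)-2-methylbut-2-enoates in place and gives 31.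

**Further compounds**

F1 | step 11 | pyrrolidine amide of 16 | CC(C)(C)[Si](c1ccccc1)(c1ccccc1)OC[C@]([C@H](O[Si](C)(C)C(C)(C)C)C[C@@H](O[Si](C)(C)C(C)(C)C)[C@H](C)C(=O)N1CCCC1)(C)/C=C/C(=C)C[Si](C)(C)C
F2 | step 11 | keteniminium triflate from F1 | CC(C)(C)[Si](c1ccccc1)(c1ccccc1)OC[C@]([C@H](O[Si](C)(C)C(C)(C)C)C[C@@H](O[Si](C)(C)C(C)(C)C)C(C)=C=[N+]1CCCC1)(C)/C=C/C(=C)C[Si](C)(C)C.[O-]S(=O)(=O)C(F)(F)F
F3 | step 11 | pyrrolidinium-ylidene (cyclobutaniminium) triflate corresponding to ketone 19 | CC(C)(C)[Si](c1ccccc1)(c1ccccc1)OC[C@]1(C)[C@@H]2C(=[N+]3CCCC3)[C@]([C@H]2C(=C)C[Si](C)(C)C)(C)[C@H](O[Si](C)(C)C(C)(C)C)C[C@H]1O[Si](C)(C)C(C)(C)C.[O-]S(=O)(=O)C(F)(F)F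
F4 | step 12 | 8-carbonitrile corresponding to 19 (nitrile anti to the C2–C5 bridge) | CC(C)(C)[Si](c1ccccc1)(c1ccccc1)OC[C@]1(C)[C@@H]2[C@@H](C#N)[C@]([C@H]2C(=C)C[Si](C)(C)C)(C)[C@H](O[Si](C)(C)C(C)(C)C)C[C@H]1O[Si](C)(C)C(C)(C)C
F5 | step 12 | 8-carbaldehyde corresponding to F4 | CC(C)(C)[Si](c1ccccc1)(c1ccccc1)OC[C@]1(C)[C@@H]2[C@@H](C=O)[C@]([C@H]2C(=C)C[Si](C)(C)C)(C)[C@H](O[Si](C)(C)C(C)(C)C)C[C@H]1O[Si](C)(C)C(C)(C)C
F6 | step 12 | 7,9-bis(TBS-oxy)-15-(TBDPS-oxy)longipin-3(12)-en-1-ol (either C1 epimer) | CC(C)(C)[Si](c1ccccc1)(c1ccccc1)OC[C@]1(C)[C@@H]2[C@H]3C(O)CC(=C)[C@@H]2[C@@]3(C)[C@H](O[Si](C)(C)C(C)(C)C)C[C@H]1O[Si](C)(C)C(C)(C)C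
F7 | step 16 | 7,9-bis{2-[bis(2,2,2-trifluoroethoxy)phosphoryl]propanoyl} ester of 29 | C/C=C(/C)C(=O)OC[C@]1(C)[C@@H]2[C@H]3C(=O)C=C(C)[C@@H]2[C@@]3(C)[C@H](OC(=O)C(C)P(=O)(OCC(F)(F)F)OCC(F)(F)F)C[C@H]1OC(=O)C(C)P(=O)(OCC(F)(F)F)OCC(F)(F)F
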